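The earlier runs and the new flask stem from a simulated flask with made-up constants; the scatter is artificial.

Initiator is what differs between the grey run and the ochre run; their free monomer charges are equal. So ask first whether the initiator simply speeds the same curve.

| flask | free monomer | initiator | remark | time |
|---|---|---|---|---|
| grey | 0.034 M | 1.2 mM | run made earlier |  |
| ochre | 0.034 M | 1.9 mM | run made earlier |  |
| flask | 0.034 M | 0.88 mM |  | 6.0 h |

- grey (time / h: monomer in chains / %, free monomer / %): 0.417: 7.1, 93.9; 0.667: 11.3, 89.2; 1.33: 21.3, 78.5; 2.50: 35.8, 64.0; 5.00: 54.2, 45.3
- ochre (time / h: monomer in chains / %, free monomer / %): 0.417: 10.1, 88.8; 1.33: 31.6, 69.1; 2.00: 42.1, 57.3; 3.00: 53.8, 45.7; 5.00: 66.4, 32.4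

(scatter of a reading: 0.3 percentage points)

* average number of monomer units in a chain (chains begun, living or dead) at 6.0 h
* part of the free monomer that has reacted at 6.0 h

- the average divides the monomer in chains by the number of chains begun, living and dead together
- steps under discussion: free monomer + initiator -> living end + monomer in chains; monomer in chains + living end -> free monomer + living end; living end + monomer in chains -> dead end; free monomer + living end -> monomer in chains + living end
- the earlier runs do not show the number of chains; that part of a forecast is a guess

To test this, use initiator-hours: the initiator charged multiplied by the time, the axis of a Selwyn plot. The grey run at 5.00 h has 21.6 M·s and leaves 45.3% free monomer. The ochre run at 3.00 h has 20.5 M·s and leaves 45.7%. The two nearly coincide, so initiator-hours can serve as the clock.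

The flask will have 19.0 M·s, just short of the ochre reading. Replacing the ochre curve by its mean slope between 2.00 h and 3.00 h, my own reckoning gives 52.0% reacted. If each initiator begins one chain, which is a guess, the average is 20.1 units.

The forecast says 50.5% (47.5% to 53.5%) and 20 (18 to 27), on the ground that “Rate is therefore proportional to initiator”. My figure for the part reacted is a little higher than its figure.

The flask gives 51.1% and 19.5.

    free monomer + initiator → living end + monomer in chains (k = 0.0320 L mol⁻¹ s⁻¹)
    monomer in chains + living end → free monomer + living end, rate k2*[living end] as long as [monomer in chains] is above zero (k = 3.10 × 10⁻⁴ s⁻¹)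
    living end + monomer in chains → dead end (k = 0.00110 L mol⁻¹ s⁻¹)
    free monomer + living end → monomer in chains + living end, rate k4*[living end]*[free monomer] (k = 0.0550 L mol⁻¹ s⁻¹)

At 6.00 h the flask still holds 6.92 × 10⁻⁴ M of living end from 0.88 mM of initiator charged. The consumption of initiator is the largest single effect on the average in this flask, though not the whole explanation: with the initiator held at its charge, the average is 3.46 instead of 19.5. A neighbour flask with 5.3 × 10⁻⁴ M of initiator reaches 11.4 M·s on the initiator-hours clock, close to the 10.8 M·s of the grey run at 2.50 h, where 64.0% free monomer was read. At 6.00 h that neighbour flask holds 62.9% free monomer.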